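**Plan**
1. Retrosynthetic cuts (azulene numbering: C3 carbinol, C3a–H, C4–O, C5=C6–CH3, C8a–CH3): the ester C4–O bond and the ring bonds C4–C5 and C5–C6 are made in one event, so C5 is removed as a CBr2 unit and a trans-hydrindene with a CH=C(CH3) alkene remains. Further cuts: C3–isopropyl, C3–O/C3a–H (alkene hydroboration), C6–CH3 (dienyl triflate), and the Robinson bonds of a hydrindenone.
2. Forward order: cyclopentane ring bought → six-membered ring by Robinson annulation → substituents → temporary cyclopropane → seven-membered ring by one-carbon ring expansion → Br helper and SiEt3 removed.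
3. Enabling feature: in the ring C3a–C4–C5–C6–C7–C8–C8a the unit C4H(O2CAr)–C5H=C6(CH3) is an allyl system with a secondary oxygen-bearing end and a methyl-bearing end. This is what a 1-methyl-7,7-dibromobicyclo[4.1.0]heptane gives on cyclopropyl→allyl cation opening with carboxylate capture; C5 is the inserted atom.
4. Stereochemistry: C8a comes from a chiral-imine Michael addition. C3a (hydroboration), C3 (isopropyl addition) and C4 (carboxylate capture) are relayed from the angular methyl, each reagent entering on the opposite face.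

Key step: step 10

Remark (assumption): hydrindane intermediates are cited in indene numbering (C3, C3a, C4=C5–CH3, C7a–CH3), and (S)-1-phenylethylamine is assumed to induce the same sense as in the 2-methylcyclohexanone series (R quaternary centre).

Step 1
Reactants: 1 2-methylcyclopentan-1-one (racemic); 2 (S)-1-phenylethan-1-amine; 3 but-3-en-2-one
Product: 6 (R)-2-methyl-2-(3-oxobutyl)cyclopentan-1-one, via imine 4 (not isolated), via Michael-adduct imine 5 (not isolated)
Conditions: (i) 2, TsOH (cat.), PhMe, reflux (−H2O); (ii) 3, THF, rt; (iii) aq. AcOH, rt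
Reagents that add atoms: water, O
Why: Asymmetric Michael addition of a chiral imine: the more substituted secondary-enamine tautomer of 4 should add to the enone through a compact aza-ene-like transition state on the face away from the phenyl group of the auxiliary, setting the quaternary centre as R, and hydrolysis releases the amine.

Step 2
Reactants: 6 (R)-2-methyl-2-(3-oxobutyl)cyclopentan-1-one
Product: 7 (R)-7a-methyl-1,2,3,6,7,7a-hexahydro-5H-inden-5-one
Conditions: KOH, MeOH, 60 °C
Reagents that add atoms: none
Why: Second stage of a Robinson annulation: the methyl-ketone enolate closes the six-membered ring on the ring carbonyl (6-enolexo aldol) and dehydration gives the conjugated enone without touching the quaternary centre.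

Step 3
Reactants: 7 (R)-7a-methyl-1,2,3,6,7,7a-hexahydro-5H-inden-5-one
Product: 8 (R)-7a-methyl-2,6,7,7a-tetrahydro-1H-inden-5-yl trifluoromethanesulfonate
Conditions: Tf2O, 2,6-di-tert-butyl-4-methylpyridine, CH2Cl2, 0 °C → rt
Reagents that add atoms: trifluoromethanesulfonic anhydride, O=S(=O)(OS(=O)(=O)C(F)(F)F)C(F)(F)F
Why: O-Triflation of the enone followed by loss of a γ-proton from the cyclopentane CH2 (the only γ-hydrogens) should give the extended, heteroannular dienyl triflate, as known for 4-en-3-one steroids; no stereocentre is involved.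

Step 4
Reactants: 8 (R)-7a-methyl-2,6,7,7a-tetrahydro-1H-inden-5-yl trifluoromethanesulfonate
Product: 9 (R)-5,7a-dimethyl-2,6,7,7a-tetrahydro-1H-indene
Conditions: MeMgBr, Fe(acac)3 (5 mol %), THF/NMP, −20 °C
Reagents that add atoms: methylmagnesium bromide, C[Mg]Br
Why: Iron-catalysed Kumada-type cross-coupling of an alkenyl triflate with a Grignard reagent replaces C–OTf by C–CH3 with the diene geometry fixed by the rings.

Step 5
Reactants: 9 (R)-5,7a-dimethyl-2,6,7,7a-tetrahydro-1H-indene
Product: 11 (3R,3aR,7aS)-5,7a-dimethyl-2,3,3a,6,7,7a-hexahydro-1H-inden-3-ol, via B-alkyl-9-BBN 10 (not isolated)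
Conditions: 9-BBN, THF, 0 °C → rt; then NaOH, 30% H2O2, 0 °C
Reagents that add atoms: 9-borabicyclo[3.3.1]nonane (boron in 10 only), B1C2CCCC1CCC2; hydrogen peroxide, OO
Why: Brown hydroboration–oxidation: of the two trisubstituted alkenes the strained cyclopentene one should react much faster with 9-BBN, boron going to the CH terminus (C3) and hydrogen to C3a in a syn addition on the face opposite the angular methyl (as in hydroboration of Δ14 steroids), which fixes the trans ring fusion, and oxidation proceeds with retention.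

Step 6
Reactants: 11 (3R,3aR,7aS)-5,7a-dimethyl-2,3,3a,6,7,7a-hexahydro-1H-inden-3-ol
Product: 12 (3aR,7aS)-5,7a-dimethyl-1,2,3a,6,7,7a-hexahydro-3H-inden-3-one
Conditions: Dess–Martin periodinane, NaHCO3, CH2Cl2, 0 °C
Reagents that add atoms: none
Why: Dess–Martin oxidation under buffered, non-basic conditions should give the β,γ-unsaturated ketone without moving the alkene into conjugation or epimerising C3a.

Step 7
Reactants: 12 (3aR,7aS)-5,7a-dimethyl-1,2,3a,6,7,7a-hexahydro-3H-inden-3-one
Product: 13 (3R,3aR,7aS)-5,7a-dimethyl-3-(propan-2-yl)-2,3,3a,6,7,7a-hexahydro-1H-inden-3-ol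
Conditions: i-PrMgCl, CeCl3 (anhydrous), THF, −78 °C; aq. NH4Cl
Reagents that add atoms: isopropylmagnesium chloride, CC(C)[Mg]Cl
Why: Organocerium 1,2-addition (Imamoto conditions): the weakly basic reagent should add faster than it enolises or reduces the ketone, and it attacks the cyclopentanone from the face of H-3a, opposite the 1,3-related angular methyl, so the hydroxyl ends cis to the methyl (3R).

Step 8
Reactants: 13 (3R,3aR,7aS)-5,7a-dimethyl-3-(propan-2-yl)-2,3,3a,6,7,7a-hexahydro-1H-inden-3-ol
Product: 14 triethyl{[(3R,3aR,7aS)-5,7a-dimethyl-3-(propan-2-yl)-2,3,3a,6,7,7a-hexahydro-1H-inden-3-yl]oxy}silane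
Conditions: TESOTf, 2,6-lutidine, CH2Cl2, −78 → 0 °C
Reagents that add atoms: triethylsilyl trifluoromethanesulfonate, CC[Si](CC)(CC)OS(=O)(=O)C(F)(F)F
Why: Silyl triflate silylation of the hindered tertiary alcohol; the silyl ether keeps the oxygen away from the carbene of step 9 and the cation of step 10 and adds bulk to the methyl face.

Step 9
Reactants: 14 triethyl{[(3R,3aR,7aS)-5,7a-dimethyl-3-(propan-2-yl)-2,3,3a,6,7,7a-hexahydro-1H-inden-3-yl]oxy}silane
Product: 15 dibromocarbene adduct of 14 (7,7-dibromobicyclo[4.1.0]heptane unit across indene C4–C5, CBr2 on the face of H-3a, other centres as in 14)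
Conditions: CHBr3, KOt-Bu, pentane, 0 °C → rt
Reagents that add atoms: bromoform, BrC(Br)Br
Why: [2+1] Cycloaddition of dibromocarbene to the electron-rich trisubstituted alkene builds the temporary cyclopropane, expected on the face of H-3a; its configuration is immaterial because both cyclopropane ring-fusion carbons are planarised in the allyl cation of step 10.

Step 10
Reactants: 15 dibromocarbene adduct of 14
Product: 16 (3R,3aS,4R,8aS)-5-bromo-6,8a-dimethyl-3-(propan-2-yl)-3-[(triethylsilyl)oxy]-1,2,3,3a,4,7,8,8a-octahydroazulen-4-yl 4-methoxybenzoate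
Conditions: 4-MeOC6H4CO2Ag (3 equiv, made in the flask from Ag2O and 4-MeOC6H4CO2H, 4 Å MS), ClCH2CH2Cl, 60 °C, dark
Reagents that add atoms: 4-methoxybenzoic acid (used as its silver(I) salt), COc1ccc(cc1)C(=O)O
Why: Silver(I) should abstract the endo bromide (the one syn to the six-membered ring, the only one whose loss lets the ring carbons turn inward) while the cyclopropane bond shared with the six-membered ring opens in a disrotatory two-electron electrocyclic sense, giving a cis-2-bromocycloheptenyl cation with a secondary terminus (future C4) and a tertiary methyl-bearing terminus (future C6), which the silver-bound 4-methoxybenzoate then captures. The closest known reaction is the silver acetate/acetic acid ring expansion of 7,7-dibromobicyclo[4.1.0]heptanes and of 1-methyl-6,6-dibromobicyclo[3.1.0]hexane to 2-bromo-3-methylcycloalk-2-enyl acetates. No ring is closed by bond formation: the seven-membered ring arises from the six-membered one only by cleavage of the zero-atom bridge, the former carbene carbon becoming ring atom C5. The one new stereocentre, C4, is set by substrate control: the angular 8a-methyl (1,3 to C4) and the C3–OSiEt3 group lie on the same face of the planar cation, so the carboxylate should enter from the face of H-3a and give the 3,4-trans ester. The step needs regioselectivity between the two allyl termini and chemoselectivity against internal capture: attack at the secondary terminus gives the tetrasubstituted bromoalkene and is the thermodynamic outcome, a tertiary allylic ester formed at the other terminus should re-ionise under the silver conditions, and the silyl ether prevents the C3 oxygen from bridging to the tertiary terminus.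

Step 11
Reactants: 16 (3R,3aS,4R,8aS)-5-bromo-6,8a-dimethyl-3-(propan-2-yl)-3-[(triethylsilyl)oxy]-1,2,3,3a,4,7,8,8a-octahydroazulen-4-yl 4-methoxybenzoate
Product: 17 (3R,3aS,4S,8aS)-6,8a-dimethyl-3-(propan-2-yl)-3-[(triethylsilyl)oxy]-1,2,3,3a,4,7,8,8a-octahydroazulen-4-yl 4-methoxybenzoate
Conditions: Bu3SnH, AIBN (cat.), PhMe, 80 °C
Reagents that add atoms: none
Why: Radical-chain hydrodebromination: the stannyl radical abstracts the vinylic bromine and the σ-vinyl radical takes hydrogen from Bu3SnH, removing the helper atom while ester, silyl ether and all stereocentres stay untouched (the descriptor at C4 changes only by priority).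

Step 12
Reactants: 17 (3R,3aS,4S,8aS)-6,8a-dimethyl-3-(propan-2-yl)-3-[(triethylsilyl)oxy]-1,2,3,3a,4,7,8,8a-octahydroazulen-4-yl 4-methoxybenzoate
Product: 18 (3R,3aS,4S,8aS)-3-hydroxy-6,8a-dimethyl-3-(propan-2-yl)-1,2,3,3a,4,7,8,8a-octahydroazulen-4-yl 4-methoxybenzoate (CNP0327211.1)
Conditions: HF·pyridine, THF, 0 °C → rt
Reagents that add atoms: none
Why: Fluoride-driven Si–O cleavage under mildly acidic conditions that should neither hydrolyse nor ionise the allylic ester, nor allow acyl migration.

**Compound list**
1 | 2-methylcyclopentan-1-one (racemic) | CC1CCCC1=O | starting material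
2 | (S)-1-phenylethan-1-amine | C[C@H](N)c1ccccc1 | starting material
3 | but-3-en-2-one (methyl vinyl ketone) | CC(=O)C=C | starting material
4 | (S)-N-(2-methylcyclopentylidene)-1-phenylethan-1-amine (in equilibrium with its secondary enamine) | CC1CCCC1=N[C@@H](C)c1ccccc1 | intermediate
5 | 4-[(1R)-1-methyl-2-{[(1S)-1-phenylethyl]imino}cyclopentyl]butan-2-one | CC(=O)CC[C@@]1(C)CCCC1=N[C@@H](C)c1ccccc1 | intermediate
6 | (R)-2-methyl-2-(3-oxobutyl)cyclopentan-1-one | CC(=O)CC[C@@]1(C)CCCC1=O | intermediate
7 | (R)-7a-methyl-1,2,3,6,7,7a-hexahydro-5H-inden-5-one | O=C1CC[C@@]2(C)CCCC2=C1 | intermediate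
8 | (R)-7a-methyl-2,6,7,7a-tetrahydro-1H-inden-5-yl trifluoromethanesulfonate | O=S(=O)(OC1=CC2=CCC[C@]2(C)CC1)C(F)(F)F | intermediate
9 | (R)-5,7a-dimethyl-2,6,7,7a-tetrahydro-1H-indene | CC1=CC2=CCC[C@]2(C)CC1 | intermediate
10 | B-alkyl-9-BBN adduct of 9 (boron on C3, syn to H-3a, trans ring fusion) | C1=C(C)CC[C@@]2(C)CC[C@@H](B3C4CCCC3CCC4)[C@H]12 | intermediate
11 | (3R,3aR,7aS)-5,7a-dimethyl-2,3,3a,6,7,7a-hexahydro-1H-inden-3-ol | C1=C(C)CC[C@@]2(C)CC[C@@H](O)[C@H]12 | intermediate
12 | (3aR,7aS)-5,7a-dimethyl-1,2,3a,6,7,7a-hexahydro-3H-inden-3-one | C1=C(C)CC[C@@]2(C)CCC(=O)[C@H]12 | intermediate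
13 | (3R,3aR,7aS)-5,7a-dimethyl-3-(propan-2-yl)-2,3,3a,6,7,7a-hexahydro-1H-inden-3-ol | C1=C(C)CC[C@@]2(C)CC[C@@](O)(C(C)C)[C@H]12 | intermediate
14 | triethyl{[(3R,3aR,7aS)-5,7a-dimethyl-3-(propan-2-yl)-2,3,3a,6,7,7a-hexahydro-1H-inden-3-yl]oxy}silane | C1=C(C)CC[C@@]2(C)CC[C@@](O[Si](CC)(CC)CC)(C(C)C)[C@H]12 | intermediate
15 | dibromocarbene adduct of 14 (dibromocyclopropane across indene C4–C5, CBr2 on the face of H-3a) | BrC1(Br)[C@H]2[C@]1(C)CC[C@@]3(C)CC[C@@](O[Si](CC)(CC)CC)(C(C)C)[C@H]23 | intermediate
16 | (3R,3aS,4R,8aS)-5-bromo-6,8a-dimethyl-3-(propan-2-yl)-3-[(triethylsilyl)oxy]-1,2,3,3a,4,7,8,8a-octahydroazulen-4-yl 4-methoxybenzoate | COc1ccc(cc1)C(=O)O[C@H]1C(Br)=C(C)CC[C@@]2(C)CC[C@@](O[Si](CC)(CC)CC)(C(C)C)[C@H]12 | intermediate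
17 | (3R,3aS,4S,8aS)-6,8a-dimethyl-3-(propan-2-yl)-3-[(triethylsilyl)oxy]-1,2,3,3a,4,7,8,8a-octahydroazulen-4-yl 4-methoxybenzoate | COc1ccc(cc1)C(=O)O[C@H]1C=C(C)CC[C@@]2(C)CC[C@@](O[Si](CC)(CC)CC)(C(C)C)[C@H]12 | intermediate
18 | (3R,3aS,4S,8aS)-3-hydroxy-6,8a-dimethyl-3-(propan-2-yl)-1,2,3,3a,4,7,8,8a-octahydroazulen-4-yl 4-methoxybenzoate | COc1ccc(C(=O)O[C@H]2C=C(C)CC[C@@]3(C)CC[C@@](O)(C(C)C)[C@H]23)cc1 | target

Total steps: 12. Longest linear sequence: 12 (fully linear from 1).

**Steps most likely to fail**

1. Step 10. The cation may be captured at the tertiary terminus or from the methyl face, may lose a proton to a bromodiene, or the silyl ether may be lost early so that the C3 oxygen bridges to the cation. Fallback: from 15 the cyclopropane would be opened with AgClO4 in aqueous acetone, water acting as nucleophile, to give the epimeric bromo allylic alcohols F1. Dess–Martin oxidation would converge both epimers on bromo enone F2, and HF·pyridine would free the tertiary alcohol to give hydroxy bromo enone F3. Me4NBH(OAc)3 in MeCN/AcOH (Saksena–Evans reduction) would then deliver hydride within a boron chelate from the C3 oxygen, that is on the methyl face, to give the 3,4-trans bromo diol F4. 4-Methoxybenzoyl chloride with DMAP in pyridine should acylate only the secondary allylic hydroxyl to give bromo ester F5, and Bu3SnH/AIBN would return the route at 18. The approach changes from intermolecular capture of a cation to intramolecular hydride delivery to a ketone.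

2. Step 5. Hydroboration may also take place at the cyclohexene double bond of the conjugated diene, or twice, or give allylic boranes that scramble. Fallback: from 8 the hydroboration would be run on the dienyl triflate, whose triflyloxy-substituted double bond is electronically deactivated so that only the cyclopentene double bond can react (9-BBN, then buffered NaBO3 oxidation), giving hydroxy alkenyl triflate F6. A Negishi coupling (MeZnCl, Pd(PPh3)4, THF) would then install the methyl group and return the route at 11.

3. Step 7. Deprotonation of the doubly activated H-3a (epimerisation to the cis ring fusion or migration of the alkene into conjugation) or β-hydride reduction of the hindered ketone may outrun addition. Fallback: from 12 the smaller sp2 nucleophile isopropenylmagnesium bromide with CeCl3, which cannot transfer a β-hydride, would give isopropenyl carbinol F7. Hydrogenation with Wilkinson's catalyst should saturate only the 1,1-disubstituted alkene and return the route at 13.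

**Further compounds**
F1 | step 10 | (3R,3aS,8aS)-5-bromo-6,8a-dimethyl-3-(propan-2-yl)-3-[(triethylsilyl)oxy]-1,2,3,3a,4,7,8,8a-octahydroazulen-4-ol (C4 epimers) | OC1C(Br)=C(C)CC[C@@]2(C)CC[C@@](O[Si](CC)(CC)CC)(C(C)C)[C@H]12
F2 | step 10 | (3R,3aR,8aS)-5-bromo-6,8a-dimethyl-3-(propan-2-yl)-3-[(triethylsilyl)oxy]-2,3,3a,7,8,8a-hexahydroazulen-4(1H)-one | O=C1C(Br)=C(C)CC[C@@]2(C)CC[C@@](O[Si](CC)(CC)CC)(C(C)C)[C@H]12
F3 | step 10 | (3R,3aR,8aS)-5-bromo-3-hydroxy-6,8a-dimethyl-3-(propan-2-yl)-2,3,3a,7,8,8a-hexahydroazulen-4(1H)-one | O=C1C(Br)=C(C)CC[C@@]2(C)CC[C@@](O)(C(C)C)[C@H]12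
F4 | step 10 | (3R,3aS,4R,8aS)-5-bromo-6,8a-dimethyl-3-(propan-2-yl)-1,2,3,3a,4,7,8,8a-octahydroazulene-3,4-diol | O[C@H]1C(Br)=C(C)CC[C@@]2(C)CC[C@@](O)(C(C)C)[C@H]12
F5 | step 10 | (3R,3aS,4R,8aS)-5-bromo-3-hydroxy-6,8a-dimethyl-3-(propan-2-yl)-1,2,3,3a,4,7,8,8a-octahydroazulen-4-yl 4-methoxybenzoate | COc1ccc(cc1)C(=O)O[C@H]1C(Br)=C(C)CC[C@@]2(C)CC[C@@](O)(C(C)C)[C@H]12
F6 | step 5 | (3R,3aR,7aR)-3-hydroxy-7a-methyl-2,3,3a,6,7,7a-hexahydro-1H-inden-5-yl trifluoromethanesulfonate | C1=C(OS(=O)(=O)C(F)(F)F)CC[C@@]2(C)CC[C@@H](O)[C@H]12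
F7 | step 7 | (3S,3aR,7aS)-5,7a-dimethyl-3-(prop-1-en-2-yl)-2,3,3a,6,7,7a-hexahydro-1H-inden-3-ol | C1=C(C)CC[C@@]2(C)CC[C@@](O)(C(C)=C)[C@H]12
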